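**Assumptions**
- The target is the trans-(2S,3S) dihydrobenzofuran. I checked this against the SMILES: with the ring drawn counter-clockwise, Ar2 lies above the ring plane and Ar1 below it.
- 5-Hydroxyveratraldehyde (1) and (2S,5S)-2,5-dimethylthiolane (11) are treated as purchasable. If 11 is not, it takes 2 steps from (2R,5R)-hexane-2,5-diol. The sulfide enantiomer that gives the (2S,3S) product must be confirmed with a model run.

## Retrosynthesis
1. Scirpusin C (15) comes from global O-demethylation of its nonamethyl ether (14), a trans-2,3-diaryl-dihydrobenzofuran.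
2. The dihydrobenzofuran is formed last, in one key step. A phenol-derived sulfone (9) is dearomatised to an o-quinone methide (o-QM). A chiral benzylic sulfonium ylide (from 13) adds to it ([4+1] annulation). The ylide face sets C3, and anti-betaine SN2 closure sets C2 trans.
3. The sulfone (9) comes from the o-hydroxybenzhydrol (7). That comes from the salicylaldehyde (5) plus a 3,5-dimethoxyphenyl Grignard. The salicylaldehyde comes from ortho-formylation of stilbene phenol (3), which is made by HWE from commercial 1.
4. Order of bond formation: stilbene C=C, then the aryl–carbinol C–C bond, then the dihydrofuran ring (C3–C3a and C2–O, with both stereocentres).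

## Forward route

**Step 1**
Reactants: 1 (5-hydroxy-3,4-dimethoxybenzaldehyde), 2 (diethyl 3,5-dimethoxybenzylphosphonate)
Product: 3, (E)-5-[2-(3,5-dimethoxyphenyl)vinyl]-2,3-dimethoxyphenol
Conditions: NaH (2.5 equiv), THF/DMF, 0 °C → 60 °C
Reagents that add atoms: none
Why: Horner–Wadsworth–Emmons olefination of the phenoxide aldehyde gives the E-stilbene selectively. The free phenol is the oxygen that will become the ring O.

**Step 2**
Reactants: 3, 4 (paraformaldehyde)
Product: 5, 2-hydroxy-3,4-dimethoxy-6-[(E)-2-(3,5-dimethoxyphenyl)vinyl]benzaldehyde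
Conditions: MgCl2, Et3N, (CH2O)n, MeCN, 80 °C
Reagents that add atoms: paraformaldehyde, C=O (adds the CHO carbon and oxygen)
Why: Casnati–Skattebøl ortho-formylation. The Mg-phenoxide delivers formaldehyde to an ortho carbon, and the only free ortho carbon is C2, between the styryl and OH groups. This also breaks the local symmetry of the 3,4,5-trioxygenated ring.

**Step 3**
Reactants: 5, 6 (1-bromo-3,5-dimethoxybenzene, used as ArMgBr prepared in situ from 6 and Mg)
Product: 7, 2-[(3,5-dimethoxyphenyl)(hydroxy)methyl]-3-[(E)-2-(3,5-dimethoxyphenyl)vinyl]-5,6-dimethoxyphenol (racemic carbinol)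
Conditions: ArMgBr (2.5 equiv), THF, −78 °C → 0 °C, then aq. NH4Cl; use crude at once
Reagents that add atoms: 3,5-dimethoxyphenylmagnesium bromide, COc1cc([Mg]Br)cc(OC)c1 (adds the Ar1 group)
Why: Grignard 1,2-addition to the aldehyde. The first equivalent deprotonates the phenol. The carbinol stereocentre is destroyed in step 6, so its configuration is irrelevant.

**Step 4**
Reactants: 7, 8 (sodium p-toluenesulfinate)
Product: 9, the diaryl(tosyl)methyl phenol (o-hydroxybenzhydryl sulfone, racemic)
Conditions: p-TolSO2Na (2 equiv), HCO2H (5 equiv), MeCN/H2O, rt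
Reagents that add atoms: sodium p-toluenesulfinate, Cc1ccc(cc1)S(=O)[O-].[Na+] (adds the Ts group)
Why: acid ionises the electron-rich o-hydroxybenzhydrol to an o-QM or benzylic cation, which sulfinate traps. The result is a bench-stable, base-labile masked o-QM.

**Step 5**
Reactants: 10 (3,4,5-trimethoxybenzyl chloride), 11 ((2S,5S)-2,5-dimethylthiolane), 12 (AgBF4)
Product: 13, (2S,5S)-2,5-dimethyl-1-(3,4,5-trimethoxybenzyl)thiolanium tetrafluoroborate
Conditions: 11 (1.2 equiv), AgBF4 (1.0 equiv), MeCN, rt, dark, 12 h; filter off AgCl
Reagents that add atoms: AgBF4, [Ag+].F[B-](F)(F)F (BF4⁻ stays as the counter-anion)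
Why: S-alkylation of the C2-symmetric sulfide gives the ylide precursor. The Ar2 unit and the chiral controller are carried in this salt.

**Step 6 (key step)**
Reactants: 9, 13
Product: 14, (2S,3S)-2,3-trans-nonamethyl scirpusin C, (2S,3S)-3-(3,5-dimethoxyphenyl)-4-[(E)-2-(3,5-dimethoxyphenyl)vinyl]-6,7-dimethoxy-2-(3,4,5-trimethoxyphenyl)-2,3-dihydrobenzofuran
Conditions: 13 (1.5 equiv), Cs2CO3 (4 equiv), CH2Cl2, 0 °C → rt, 24 h, Ar; recover sulfide 11
Reagents that add atoms: none (base only)
Why: The phenoxide of 9 loses sulfinate (E1cB) to give a dearomatised o-quinone methide. The semistabilised ylide from 13 adds 1,4 to the exocyclic carbon. The ylide face sets C3, and anti-betaine formation followed by 5-exo phenoxide SN2 closure with loss of sulfide 11 sets C2 trans. The ring re-aromatises on closure.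
Proposed new method: the mechanistic reasoning is as above. The closest known chemistry is sulfonium-ylide [4+1] annulation of o-QMs with achiral ylides, which gives trans-2,3-dihydrobenzofurans. The chiral-sulfide facial control is borrowed from sulfide-mediated asymmetric epoxidation of aldehydes, which gives trans-stilbene oxides.

**Step 7**
Reactants: 14
Product: 15, scirpusin C
Conditions: BBr3 (20 equiv), CH2Cl2, −78 → 0 °C, 4 h; MeOH quench; degassed work-up; RP-HPLC
Reagents that add atoms: none (each OMe becomes OH; the methyl is lost as MeBr)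
Why: BBr3 cleaves all nine aryl methyl ethers. This is the standard permethyl ether deprotection used for ε-viniferin-type compounds. The E-alkene and both C2/C3 stereocentres are untouched because no step acts on them.

**Checks**
- Ring sizes match the target: a 2,3-dihydrobenzofuran with a 4-styryl group and 6,7-dihydroxy on the fused ring.
- Substituents match: C3 carries 3,5-dihydroxyphenyl and C2 carries 3,4,5-trihydroxyphenyl.
- The styryl aryl ring is 3,5-dihydroxyphenyl.
- Both stereocentres arise only in step 6 and are not touched afterwards.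

## Compound list
1 | 5-hydroxy-3,4-dimethoxybenzaldehyde | O=Cc1cc(O)c(OC)c(OC)c1 | starting material
2 | diethyl 3,5-dimethoxybenzylphosphonate | CCOP(=O)(OCC)Cc1cc(OC)cc(OC)c1 | starting material
3 | (E)-5-[2-(3,5-dimethoxyphenyl)vinyl]-2,3-dimethoxyphenol | COc1cc(/C=C/c2cc(O)c(OC)c(OC)c2)cc(OC)c1 | intermediate
4 | paraformaldehyde (monomer) | C=O | starting material
5 | 2-hydroxy-3,4-dimethoxy-6-[(E)-2-(3,5-dimethoxyphenyl)vinyl]benzaldehyde | COc1cc(/C=C/c2cc(OC)c(OC)c(O)c2C=O)cc(OC)c1 | intermediate
6 | 1-bromo-3,5-dimethoxybenzene | COc1cc(Br)cc(OC)c1 | starting material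
7 | 2-[(3,5-dimethoxyphenyl)(hydroxy)methyl]-3-[(E)-2-(3,5-dimethoxyphenyl)vinyl]-5,6-dimethoxyphenol (racemic) | COc1cc(/C=C/c2cc(OC)c(OC)c(O)c2C(O)c2cc(OC)cc(OC)c2)cc(OC)c1 | intermediate
8 | sodium p-toluenesulfinate | Cc1ccc(cc1)S(=O)[O-].[Na+] | starting material
9 | o-hydroxybenzhydryl p-tolyl sulfone (racemic) | COc1cc(/C=C/c2cc(OC)c(OC)c(O)c2C(c2cc(OC)cc(OC)c2)S(=O)(=O)c2ccc(C)cc2)cc(OC)c1 | intermediate
10 | 3,4,5-trimethoxybenzyl chloride | COc1cc(CCl)cc(OC)c1OC | starting material
11 | (2S,5S)-2,5-dimethyltetrahydrothiophene | C[C@H]1CC[C@H](C)S1 | starting material (chiral controller, recovered)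
12 | silver tetrafluoroborate | [Ag+].F[B-](F)(F)F | reagent
13 | (2S,5S)-2,5-dimethyl-1-(3,4,5-trimethoxybenzyl)thiolanium BF4 | COc1cc(C[S+]2[C@@H](C)CC[C@@H]2C)cc(OC)c1OC.F[B-](F)(F)F | intermediate
14 | (2S,3S)-nonamethyl scirpusin C | COc1cc(OC)cc(/C=C/c2cc(OC)c(OC)c3c2[C@H](c2cc(OC)cc(OC)c2)[C@@H](c2cc(OC)c(OC)c(OC)c2)O3)c1 | intermediate
15 | scirpusin C | Oc1cc(O)cc(/C=C/c2cc(O)c(O)c3c2[C@H](c2cc(O)cc(O)c2)[C@@H](c2cc(O)c(O)c(O)c2)O3)c1 | target

## Totals
- Total steps: 7.
- Longest linear sequence: 6 steps (1 → 3 → 5 → 7 → 9 → 14 → 15).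

## Three steps most likely to fail
1. **Step 6 (o-QM/ylide annulation).**
   - Risks: the ee of the chiral sulfide induction may be modest, the benzylic betaine may ionise (giving cis/trans mixtures), and the o-QM may oligomerise.
   - Fallback: run the same sequence with an achiral sulfide (tetrahydrothiophene) to get racemic trans-14, then resolve the neutral nonamethyl ether by preparative chiral-phase HPLC. This swaps asymmetric induction for resolution.
2. **Step 2 (formylation at the hindered C2).**
   - Risk: low conversion because C2 sits between the styryl and OH groups.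
   - Fallback: protect 3 as its MOM ether and lithiate ortho to the OMOM group. Add 3,5-dimethoxybenzaldehyde directly to give the carbinol. Remove the MOM group in acid to reach 7 in place of steps 2 and 3.
3. **Step 7 (BBr3 global demethylation).**
   - Risks: the benzylic C2–O ether may ionise and epimerise or ring-open under Lewis acid, and the pyrogallol is oxidation-prone.
   - Fallback: rebuild the sequence with O-allyl or O-MOM ring protection in place of methyl ethers. Remove them under mild Pd(0)/silane or dilute HCl/MeOH conditions.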